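**Plan**

- Retrosynthesis: first the side-chain ester C–O bond (back to shikonin and 3-acetoxy-3-methylbutanoic acid), then both carbonyl–aryl bonds C1–C8a and C4–C4a of the quinone ring in one retro-(4+2) step, then the bond between the succinate α-carbon and the carbinol carbon (aldol).
- Enabling feature: in the 5,8-dihydroxy-1,4-naphthoquinone core the quinone ring B (C1–C4, C4a, C8a) and the hydroquinone ring A (C4a, C5–C8, C8a) are tautomers through the 4a,8a-dihydro-1,4,5,8-tetrone. That tetrone is the adduct of p-benzoquinone (C4a, C5–C8, C8a) and the C1–C4 unit at the bis-enol level of a succinic anhydride, a 3-substituted 2,5-bis(silyloxy)furan whose ring oxygen locks the diene cisoid.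
- Forward: an Evans aldol joins a succinate to 4-methylpent-3-enal; silylation, auxiliary cleavage and dehydration give the anhydride; twofold silylation gives the furan; the Diels–Alder reaction with benzoquinone closes ring B while the benzoquinone ring aromatises to ring A; desilylation and Steglich esterification finish.
- Stereochemistry: the single (R) carbinol centre comes from the (S)-4-benzyloxazolidinone-controlled boron aldol; the neighbouring α-centre is erased in the furan.

Key step: step 8

Remark: the SMILES is read as the (R)-ester (shikonin series); the α-carbon centre of 9–15 is drawn as formed but need not stay pure, since it becomes sp2 in 16.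

**Route**

Step 1
Reactants: 1 4-tert-butoxy-4-oxobutanoic acid (mono-tert-butyl succinate); 2 (S)-4-benzyl-1,3-oxazolidin-2-one
Product: 4 tert-butyl 4-[(4S)-4-benzyl-2-oxo-1,3-oxazolidin-3-yl]-4-oxobutanoate, via mixed pivalic anhydride 3 (not isolated)
Conditions: 1, PivCl, Et3N, THF, −20 °C; then 2, LiCl, −20 °C → rt
Reagents that add atoms: none
Why: N-acylation of the oxazolidinone through the mixed pivalic anhydride (LiCl/Et3N protocol) is standard for Evans imides, and the hindered tert-butyl ester is inert.

Step 2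
Reactants: 5 4-methylpent-3-en-1-ol
Product: 6 4-methylpent-3-enal
Conditions: DMP, CH2Cl2, 0 °C → rt; cold pentane filtration, used at once
Reagents that add atoms: none
Why: Dess–Martin oxidation is neutral and fast, so the β,γ-unsaturated aldehyde should form without migration of the double bond into conjugation.

Step 3
Reactants: 4 imide; 6 4-methylpent-3-enal
Product: 9 tert-butyl (3S,4R)-3-[(4S)-4-benzyl-2-oxo-1,3-oxazolidine-3-carbonyl]-4-hydroxy-7-methyloct-6-enoate, via dibutylboron enolate 7 (not isolated), via dibutylboron aldolate 8 (not isolated)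
Conditions: 4, Bu2BOTf, iPr2NEt, CH2Cl2, 0 °C; then 6, −78 → 0 °C; pH 7 buffer, MeOH, 30% H2O2, 0 °C
Reagents that add atoms: none
Why: Evans syn aldol in which the (Z)-boron enolate, formed on the imide side only, reacts through a Zimmerman–Traxler chair on the face dictated by the (S)-benzyl auxiliary, setting the (4R) carbinol and (3S) α-centres, while the tert-butyl ester keeps the aldol from lactonising.

Step 4
Reactants: 9 aldol adduct
Product: 12 (3S,4R)-3-[(4S)-4-benzyl-2-oxo-1,3-oxazolidine-3-carbonyl]-4-[(tert-butyldimethylsilyl)oxy]-7-methyloct-6-enoic acid, via silyl ether tert-butyl ester 10 (not isolated), via trimethylsilyl ester 11 (not isolated)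
Conditions: TBSOTf, 2,6-lutidine, CH2Cl2, −78 → 0 °C; then TMSOTf, 0 °C → rt; pH 5 buffer
Reagents that add atoms: tert-butyldimethylsilyl triflate (TBSOTf), CC(C)(C)[Si](C)(C)OS(=O)(=O)C(F)(F)F
Why: Silyl triflate with 2,6-lutidine first silylates the secondary alcohol and TMSOTf then cleaves the tert-butyl ester by carbonyl O-silylation and loss of 2-methylpropene, the labile trimethylsilyl ester being hydrolysed on work-up while the buffered medium spares the prenyl alkene and the imide.

Step 5
Reactants: 12 silyl ether acid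
Product: 14 (2S)-2-[(1R)-1-[(tert-butyldimethylsilyl)oxy]-4-methylpent-3-en-1-yl]butanedioic acid, via peroxy acid 13 (not isolated)
Conditions: LiOH, 30% H2O2, THF/H2O (3:1), 0 °C; then aq. Na2SO3; 1 M HCl to pH 3
Reagents that add atoms: hydrogen peroxide, OO
Why: LiOOH attacks the exocyclic imide carbonyl selectively (standard auxiliary removal, the peroxy acid being reduced by sulfite), the silyl ether blocks lactonisation of the diacid, and the isolated alkene is inert to basic peroxide.

Step 6
Reactants: 14 diacid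
Product: 15 (3S)-3-[(1R)-1-[(tert-butyldimethylsilyl)oxy]-4-methylpent-3-en-1-yl]oxolane-2,5-dione
Conditions: DCC, CH2Cl2, 0 °C → rt; filtration
Reagents that add atoms: none
Why: Carbodiimide dehydration of a succinic acid to its five-membered cyclic anhydride is fast and neutral, so the silyl ether and the alkene should be untouched.

Step 7
Reactants: 15 anhydride
Product: 16 3-[(1R)-1-[(tert-butyldimethylsilyl)oxy]-4-methylpent-3-en-1-yl]-2,5-bis(trimethylsilyloxy)furan
Conditions: TMSOTf (2.2 equiv), Et3N (2.6 equiv), Et2O, −20 → 0 °C; pentane, filtration and concentration under argon, used at once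
Reagents that add atoms: trimethylsilyl triflate (TMSOTf), C[Si](C)(C)OS(=O)(=O)C(F)(F)F
Why: Twofold soft enolisation and O-silylation of a succinic anhydride gives the aromatic 2,5-bis(silyloxy)furan (a bis silyl ketene acetal), and since no free enolate is formed and excess amine buffers the silyl triflate, the β-silyloxy group should not be expelled and the carbinol centre is not touched.

Step 8
Reactants: 16 bis(silyloxy)furan; 17 p-benzoquinone
Product: 20 2-[(1R)-1-[(tert-butyldimethylsilyl)oxy]-4-methylpent-3-en-1-yl]-5,8-dihydroxynaphthalene-1,4-dione (shikonin TBS ether), via oxa-bridged cycloadduct 18 (not isolated), via ene-tetrone tautomer 19 (not isolated)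
Conditions: 17 (1.2 equiv), toluene, −40 °C → rt, dark, argon; then THF, aq. citric acid, 0 °C → rt
Reagents that add atoms: none
Why: In a normal-demand Diels–Alder reaction the electron-rich furan 16 adds through C2 and C5 to one C=C bond of benzoquinone, forming both carbonyl-carbon to ring-fusion-carbon bonds at once and giving the 7-oxanorbornene bis(silyl ketal) 18. On mild acid the two bridgehead O-silyl ketals collapse with loss of the disiloxane, which opens the oxygen bridge to the ene-tetrone 19, and twofold enolisation of its two ring-fusion hydrogens turns the former benzoquinone ring into the aromatic hydroquinone ring of 20 without any oxidant. The closest known reaction type is the Diels–Alder reaction of 2,5-bis(trimethylsilyloxy)furans derived from succinic anhydrides with electron-poor alkenes and alkynes, which delivers hydroquinones and quinones after collapse of the bridge. The six-membered quinone ring is closed by an intermolecular suprafacial (4+2) cycloaddition in which the furan oxygen, a temporary bridge that ends in the siloxane, holds the diene cisoid. No stereocentre is created in the product, since the four transient centres of 18 (endo or exo) are all erased and the existing carbinol centre is a spectator bearing a poor leaving group. The step needs periselectivity for cycloaddition across C2/C5 over Mukaiyama–Michael addition through C4 and over silyl-transfer redox, which the absence of Lewis acid and triflate salt, the non-polar solvent and the low temperature should secure; regiochemistry does not arise because benzoquinone is symmetrical and the two naphthazarin tautomers are one compound, and the unactivated prenyl alkene does not compete.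

Step 9
Reactants: 20 shikonin TBS ether
Product: 21 shikonin, 5,8-dihydroxy-2-[(1R)-1-hydroxy-4-methylpent-3-en-1-yl]naphthalene-1,4-dione
Conditions: HF·pyridine, pyridine, THF, 0 °C → rt (polypropylene flask)
Reagents that add atoms: none
Why: Buffered fluoride desilylation of a secondary TBS ether is mild enough to avoid acid-induced cyclisation onto the prenyl alkene and base-induced decomposition of the naphthazarin, and the C–O bond of the stereocentre is not broken.

Step 10
Reactants: 22 3-hydroxy-3-methylbutanoic acid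
Product: 23 3-acetoxy-3-methylbutanoic acid
Conditions: AcCl, CH2Cl2, 0 °C → rt; evaporation; aqueous work-up
Reagents that add atoms: acetyl chloride, CC(=O)Cl
Why: Acetyl chloride O-acetylates tertiary hydroxy acids without added base, as in the preparation of acetoxyisobutyric acid, so the base-promoted loss of the β-oxygen is avoided.

Step 11
Reactants: 21 shikonin; 23 3-acetoxy-3-methylbutanoic acid
Product: 24 (1R)-1-(5,8-dihydroxy-1,4-dioxo-1,4-dihydronaphthalen-2-yl)-4-methylpent-3-en-1-yl 3-acetoxy-3-methylbutanoate (β-acetoxyisovalerylshikonin)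
Conditions: DCC, DMAP (cat.), CH2Cl2, 0 °C → rt
Reagents that add atoms: none
Why: Steglich esterification should acylate only the side-chain secondary alcohol, because the two peri phenols are locked in hydrogen bonds to the quinone carbonyls, and acyl transfer leaves the C–O bond of the stereocentre intact, so the (R) configuration is retained.

**Compound list**

1 | 4-tert-butoxy-4-oxobutanoic acid (mono-tert-butyl succinate) | CC(C)(C)OC(=O)CCC(=O)O | starting material
2 | (S)-4-benzyl-1,3-oxazolidin-2-one | O=C1N[C@@H](Cc2ccccc2)CO1 | starting material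
3 | 4-tert-butoxy-4-oxobutanoic pivalic anhydride | CC(C)(C)OC(=O)CCC(=O)OC(=O)C(C)(C)C | intermediate
4 | tert-butyl 4-[(4S)-4-benzyl-2-oxo-1,3-oxazolidin-3-yl]-4-oxobutanoate | CC(C)(C)OC(=O)CCC(=O)N1C(=O)OC[C@@H]1Cc1ccccc1 | intermediate
5 | 4-methylpent-3-en-1-ol | CC(C)=CCCO | starting material
6 | 4-methylpent-3-enal | CC(C)=CCC=O | intermediate
7 | tert-butyl (Z)-4-[(4S)-4-benzyl-2-oxo-1,3-oxazolidin-3-yl]-4-[(dibutylboranyl)oxy]but-3-enoate | CCCCB(CCCC)O/C(=C\CC(=O)OC(C)(C)C)N1C(=O)OC[C@@H]1Cc1ccccc1 | intermediate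
8 | tert-butyl (3S,4R)-3-[(4S)-4-benzyl-2-oxo-1,3-oxazolidine-3-carbonyl]-4-[(dibutylboranyl)oxy]-7-methyloct-6-enoate | CC(C)=CC[C@@H](OB(CCCC)CCCC)[C@H](CC(=O)OC(C)(C)C)C(=O)N1C(=O)OC[C@@H]1Cc1ccccc1 | intermediate
9 | tert-butyl (3S,4R)-3-[(4S)-4-benzyl-2-oxo-1,3-oxazolidine-3-carbonyl]-4-hydroxy-7-methyloct-6-enoate | CC(C)=CC[C@@H](O)[C@H](CC(=O)OC(C)(C)C)C(=O)N1C(=O)OC[C@@H]1Cc1ccccc1 | intermediate
10 | tert-butyl (3S,4R)-3-[(4S)-4-benzyl-2-oxo-1,3-oxazolidine-3-carbonyl]-4-[(tert-butyldimethylsilyl)oxy]-7-methyloct-6-enoate | CC(C)=CC[C@@H](O[Si](C)(C)C(C)(C)C)[C@H](CC(=O)OC(C)(C)C)C(=O)N1C(=O)OC[C@@H]1Cc1ccccc1 | intermediate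
11 | trimethylsilyl (3S,4R)-3-[(4S)-4-benzyl-2-oxo-1,3-oxazolidine-3-carbonyl]-4-[(tert-butyldimethylsilyl)oxy]-7-methyloct-6-enoate | CC(C)=CC[C@@H](O[Si](C)(C)C(C)(C)C)[C@H](CC(=O)O[Si](C)(C)C)C(=O)N1C(=O)OC[C@@H]1Cc1ccccc1 | intermediate
12 | (3S,4R)-3-[(4S)-4-benzyl-2-oxo-1,3-oxazolidine-3-carbonyl]-4-[(tert-butyldimethylsilyl)oxy]-7-methyloct-6-enoic acid | CC(C)=CC[C@@H](O[Si](C)(C)C(C)(C)C)[C@H](CC(=O)O)C(=O)N1C(=O)OC[C@@H]1Cc1ccccc1 | intermediate
13 | (2S,3R)-3-[(tert-butyldimethylsilyl)oxy]-2-(carboxymethyl)-6-methylhept-5-eneperoxoic acid | CC(C)=CC[C@@H](O[Si](C)(C)C(C)(C)C)[C@H](CC(=O)O)C(=O)OO | intermediate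
14 | (2S)-2-[(1R)-1-[(tert-butyldimethylsilyl)oxy]-4-methylpent-3-en-1-yl]butanedioic acid | CC(C)=CC[C@@H](O[Si](C)(C)C(C)(C)C)[C@H](CC(=O)O)C(=O)O | intermediate
15 | (3S)-3-[(1R)-1-[(tert-butyldimethylsilyl)oxy]-4-methylpent-3-en-1-yl]oxolane-2,5-dione | CC(C)=CC[C@@H](O[Si](C)(C)C(C)(C)C)[C@@H]1CC(=O)OC1=O | intermediate
16 | 3-[(1R)-1-[(tert-butyldimethylsilyl)oxy]-4-methylpent-3-en-1-yl]-2,5-bis(trimethylsilyloxy)furan | CC(C)=CC[C@@H](O[Si](C)(C)C(C)(C)C)c1cc(O[Si](C)(C)C)oc1O[Si](C)(C)C | intermediate
17 | p-benzoquinone (cyclohexa-2,5-diene-1,4-dione) | O=C1C=CC(=O)C=C1 | starting material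
18 | 2-[(1R)-1-[(tert-butyldimethylsilyl)oxy]-4-methylpent-3-en-1-yl]-1,4-bis(trimethylsilyloxy)-1,4,4a,8a-tetrahydro-1,4-epoxynaphthalene-5,8-dione (ring stereocentres transient, unspecified) | CC(C)=CC[C@@H](O[Si](C)(C)C(C)(C)C)C1=CC2(O[Si](C)(C)C)OC1(O[Si](C)(C)C)C1C(=O)C=CC(=O)C12 | intermediate
19 | 2-[(1R)-1-[(tert-butyldimethylsilyl)oxy]-4-methylpent-3-en-1-yl]-4a,8a-dihydronaphthalene-1,4,5,8-tetrone | CC(C)=CC[C@@H](O[Si](C)(C)C(C)(C)C)C1=CC(=O)C2C(=O)C=CC(=O)C2C1=O | intermediate
20 | 2-[(1R)-1-[(tert-butyldimethylsilyl)oxy]-4-methylpent-3-en-1-yl]-5,8-dihydroxynaphthalene-1,4-dione (shikonin TBS ether) | CC(C)=CC[C@@H](O[Si](C)(C)C(C)(C)C)C1=CC(=O)c2c(O)ccc(O)c2C1=O | intermediate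
21 | shikonin, 5,8-dihydroxy-2-[(1R)-1-hydroxy-4-methylpent-3-en-1-yl]naphthalene-1,4-dione | CC(C)=CC[C@@H](O)C1=CC(=O)c2c(O)ccc(O)c2C1=O | intermediate
22 | 3-hydroxy-3-methylbutanoic acid | CC(C)(O)CC(=O)O | starting material
23 | 3-acetoxy-3-methylbutanoic acid | CC(=O)OC(C)(C)CC(=O)O | intermediate
24 | (1R)-1-(5,8-dihydroxy-1,4-dioxo-1,4-dihydronaphthalen-2-yl)-4-methylpent-3-en-1-yl 3-acetoxy-3-methylbutanoate | CC(=O)OC(C)(C)CC(=O)O[C@H](CC=C(C)C)C1=CC(=O)c2c(O)ccc(O)c2C1=O | target

**Step count and risks**

Total steps: 11. Longest linear sequence: 9 (steps 1, 3, 4, 5, 6, 7, 8, 9, 11).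

Step 8. The furan may add to the quinone by conjugate addition through C4 or pass its silyl groups to the quinone by electron transfer instead of cycloadding, and the furfuryl-type silyl ether may ionise. The fallback sets out from 16 and replaces the quinone by an aryne, which can accept neither an electron nor a conjugate addition. 3,6-Dimethoxybenzyne F1, generated from commercial 2-bromo-1,4-dimethoxybenzene with LiN(iPr)2 (THF, −78 °C → rt) in the presence of 16, should add across C2/C5 to give 2-[(1R)-1-(tert-butyldimethylsilyloxy)-4-methylpent-3-enyl]-5,8-dimethoxy-1,4-bis(trimethylsilyloxy)-1,4-dihydro-1,4-epoxynaphthalene F2. Aqueous citric acid should collapse this to 2-[(1R)-1-(tert-butyldimethylsilyloxy)-4-methylpent-3-enyl]-5,8-dimethoxynaphthalene-1,4-dione F3. BCl3 (CH2Cl2, −78 °C) should then remove the two peri methyl ethers by chelation to the quinone carbonyls, and the route is rejoined at 20.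

Step 4. Cleavage of the tert-butyl ester by the silyl triflate may be incomplete, or the activated ester may be attacked by the neighbouring silyl ether oxygen, with lactonisation and loss of the TBS group. The fallback sets out from 9 and stops after the first stage (TBSOTf, 2,6-lutidine, −78 °C), so that 10 is isolated. LiOH/H2O2 then removes the auxiliary to give (2S)-4-tert-butoxy-2-[(1R)-1-(tert-butyldimethylsilyloxy)-4-methylpent-3-enyl]-4-oxobutanoic acid F4. The neutral Ghosez reagent (1-chloro-N,N,2-trimethylprop-1-en-1-amine, CH2Cl2, 0 °C → rt) should convert the acid into its chloride, which the tert-butyl ester carbonyl attacks with loss of the tert-butyl group, closing the anhydride directly. The route is rejoined at 15.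

Step 11. The activated β-acetoxy acid may lose acetate by base-promoted elimination at the acylpyridinium stage, giving the 3-methylbut-2-enoyl ester, or rearrange to the N-acylurea. The fallback sets out from 21 and activates an acid without a β-leaving group. Steglich coupling with the hydroxy acid 22 should give (1R)-1-(5,8-dihydroxy-1,4-dioxo-1,4-dihydronaphthalen-2-yl)-4-methylpent-3-en-1-yl 3-hydroxy-3-methylbutanoate F5. Exhaustive acetylation (Ac2O, DMAP, Et3N, CH2Cl2) should give (1R)-1-(5,8-diacetoxy-1,4-dioxo-1,4-dihydronaphthalen-2-yl)-4-methylpent-3-en-1-yl 3-acetoxy-3-methylbutanoate F6. The two aryl acetates, far more labile than the alkyl esters, are then removed selectively (NH4OAc, aq. MeOH, rt), and the route is rejoined at 24.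

**Further compounds**

F1 | step 8 | 3,6-dimethoxybenzyne (1,2-didehydro-3,6-dimethoxybenzene) | COC1=CC=C(OC)C#C1
F2 | step 8 | 2-[(1R)-1-[(tert-butyldimethylsilyl)oxy]-4-methylpent-3-en-1-yl]-5,8-dimethoxy-1,4-bis(trimethylsilyloxy)-1,4-dihydro-1,4-epoxynaphthalene | CC(C)=CC[C@@H](O[Si](C)(C)C(C)(C)C)C1=CC2(O[Si](C)(C)C)OC1(O[Si](C)(C)C)c1c(OC)ccc(OC)c12
F3 | step 8 | 2-[(1R)-1-[(tert-butyldimethylsilyl)oxy]-4-methylpent-3-en-1-yl]-5,8-dimethoxynaphthalene-1,4-dione | CC(C)=CC[C@@H](O[Si](C)(C)C(C)(C)C)C1=CC(=O)c2c(OC)ccc(OC)c2C1=O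
F4 | step 4 | (2S)-4-tert-butoxy-2-[(1R)-1-[(tert-butyldimethylsilyl)oxy]-4-methylpent-3-en-1-yl]-4-oxobutanoic acid | CC(C)=CC[C@@H](O[Si](C)(C)C(C)(C)C)[C@H](CC(=O)OC(C)(C)C)C(=O)O
F5 | step 11 | (1R)-1-(5,8-dihydroxy-1,4-dioxo-1,4-dihydronaphthalen-2-yl)-4-methylpent-3-en-1-yl 3-hydroxy-3-methylbutanoate | CC(C)=CC[C@@H](OC(=O)CC(C)(C)O)C1=CC(=O)c2c(O)ccc(O)c2C1=O
F6 | step 11 | (1R)-1-(5,8-diacetoxy-1,4-dioxo-1,4-dihydronaphthalen-2-yl)-4-methylpent-3-en-1-yl 3-acetoxy-3-methylbutanoate | CC(C)=CC[C@@H](OC(=O)CC(C)(C)OC(C)=O)C1=CC(=O)c2c(OC(C)=O)ccc(OC(C)=O)c2C1=O
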